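Hold to one invariant: every mole of partner charged stays in the books, as free partner, as catalyst intermediate B, inside target, or as decomposed reagent, so a yield is a statement about how the partner divides.

| setting | oak | larch | birch | gamma | beta | delta |
|---|---|---|---|---|---|---|
| starting material | 0.062 M | 0.062 M | 0.12 M | 0.062 M | 0.062 M | 0.062 M |
| partner | 1.7 equiv | 2.6 equiv | 1.2 equiv | 1.20 equiv | 1.20 equiv | 1.20 equiv |
| free catalyst | 1 mol% | 1 mol% | 1 mol% | 1 mol% | 1 mol% | 1 mol% |
| temperature | −25 °C | 5 °C | −25 °C | −20 °C | 5 °C | 30 °C |
| remark | run made earlier | run made earlier | run made earlier |  |  |  |
| time |  |  |  | 3.0 min | 3.0 min | 3.0 min |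

| run | time / s | starting material / % | catalyst intermediate A / % | target / % | catalyst intermediate B / % |
|---|---|---|---|---|---|
| oak | 25.0 | 92.2 | 0.8 | 7.8 | 0.3 |
| oak | 50.0 | 86.1 | 0 | 12.7 | 1.1 |
| oak | 80.0 | 79.0 | 0.9 | 19.8 | 0.9 |
| oak | 120 | 70.1 | 0.2 | 28.0 | 0.4 |
| larch | 10.0 | 74.5 | 0.2 | 25.7 | 0 |
| larch | 12.0 | 71.3 | 0.3 | 28.3 | 0 |
| larch | 25.0 | 60.4 | 1.9 | 39.7 | 0 |
| larch | 40.0 | 58.8 | 1.1 | 39.9 | 1.1 |
| birch | 25.0 | 90.5 | 0 | 8.8 | 0.1 |
| birch | 50.0 | 82.6 | 0.8 | 17.5 | 0 |
| birch | 80.0 | 73.6 | 0.2 | 25.3 | 0.5 |
| birch | 120 | 62.4 | 1.2 | 36.7 | 1.2 |

(standard deviation of a reading: 0.5 percentage points)

- target is meant together with its crystals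
- solid, in amounts per volume of the solution: crystals
- reactions considered so far: starting material + free catalyst -> catalyst intermediate A; partner + catalyst intermediate A -> catalyst intermediate B; catalyst intermediate B <-> free catalyst + target; partner -> decomposed reagent; crystals <-> target

- which of these there is most of at the end, counted by the starting material in it, gamma (catalyst intermediate B / target / starting material / catalyst intermediate A)
- which of these there is most of at the end, counted by the starting material in it, beta (catalyst intermediate B / target / starting material / catalyst intermediate A)
- which of these there is most of at the end, counted by the starting material in it, delta (catalyst intermediate B / target / starting material / catalyst intermediate A)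
- amount of the one of these that there is most of at the end, in percent of the starting material charged, gamma
- amount of the one of these that there is most of at the end, in percent of the starting material charged, beta
- amount of the one of these that there is most of at the end, in percent of the starting material charged, delta

Open the ledger on larch, which shares its 5 °C and its 0.062 M of starting material with beta. There 41.2% of the starting material has gone by 40.0 s, and target reads 39.7% at 25.0 s and 39.9% at the last reading, a step smaller than the scatter of 0.5 percentage points, although 2.6 equiv of partner were charged and starting material remains. Enter one partner for each target, write the balance of the larch charge to decomposed reagent, and treat partner as the limiting reagent in practice, whatever its excess on paper.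

A first answer scales that entry with the charge, so that the 1.20 equiv of beta consume 19.0% of the starting material. Now put that answer back in and question what it assumes, that turnover is proportional to partner. Oak and birch can test this at equal loading and equal time, where the percentage consumed measures the turnover of one catalyst: they show 29.9% and 37.6% at 120 s, while partner concentration rises by a factor of 1.37. Call the partner order, an apparent reaction order, the power of partner concentration that turnover follows, read off these two scattered readings as 0.734, and take the whole rise as the partner's, though starting material moved too.

If partner decays first-order, with temperature, starting concentration and loading held, turnover summed over the partner's lifetime scales as the charge raised to that order. The second round therefore gives beta 23.4% consumed, so commit to 76.6% of starting material left in beta, well ahead of target, which holds at most that consumed share, with the balance of the partner entered as decomposed reagent.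

The forecast gives starting material the lead at 58%, 80% and 95% for gamma, beta and delta, on the ground of “decomposition of the partner setting the yield when warm”.

The flasks give starting material 54.8% in gamma, 74.1% in beta and 89.5% in delta, more than target in each.

    starting material + free catalyst → catalyst intermediate A (k = 23.0 L mol⁻¹ s⁻¹, Ea = 35.0 kJ mol⁻¹)
    partner + catalyst intermediate A → catalyst intermediate B (k = 15.0 L mol⁻¹ s⁻¹, Ea = 38.0 kJ mol⁻¹)
    catalyst intermediate B ⇌ free catalyst + target (K = 0.0360 M, k = 1.40 s⁻¹, Ea = 69.0 kJ mol⁻¹, ΔH = 17.0 kJ mol⁻¹)
    partner → decomposed reagent (k = 0.00570 s⁻¹, Ea = 70.0 kJ mol⁻¹)
    crystals ⇌ target, rate k5*(cs5 - [target]) while solid is left; crystals form when [target] > cs5 (solubility = 12.0 mM, k = 0.0750 s⁻¹)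
    (constants at −20 °C)

Beta stands at 74.1% against my 76.6%, and its books close with target at 24.9% and decomposed reagent at 0.951 of the starting material charged, with 0% of the partner free and catalyst intermediate B at 0%. Now take the beta flask to 1.65 equiv of partner: raising the consumed 25.9% by the charge ratio to the power 0.734 moves starting material by 6.8 points, and that flask has moved by 6 points.

The readings come from a simulation for an exercise.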